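(The data stem from a simulated flask for an exercise.)

- Late in each run the readings stop climbing, so take the mean of the last three readings as the plateau, and ask what it is a fraction of.

| flask | starting complex | incoming ligand | temperature | remark | time |
|---|---|---|---|---|---|
| Monday's | 0.10 M | 0.10 M | 25 °C | run made earlier |  |
| Sunday's | 0.050 M | 0.10 M | 40 °C | run made earlier |  |
| Thursday's | 0.20 M | 0.10 M | 25 °C | run made earlier |  |
| Friday's | 0.10 M | 0.050 M | 40 °C | run made earlier |  |
| theta | 0.10 M | 0.100 M (fed, over 15 min) |  | the addition at 20 °C, then warmed to 40 °C; the feed brings no volume worth counting | 25 min |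
| eta | 0.10 M | 0.100 M |  | everything together at the start at 20 °C, warmed to 40 °C at 15 min | 25 min |
| epsilon | 0.10 M | 0.100 M (fed, over 15 min) | 40 °C | all else is in the flask from the start; the feed brings no volume worth counting | 25 min |
| alpha | 0.10 M (fed, over 15 min) | 0.100 M | 40 °C | all else is in the flask from the start; the feed brings no volume worth counting | 25 min |

| run | time / min | complex with two exchanged / % |
|---|---|---|
| Monday's | 4.00 | 3.2 |
| Monday's | 12.0 | 12.4 |
| Monday's | 25.0 | 18.5 |
| Monday's | 40.0 | 18.6 |
| Monday's | 50.0 | 19.4 |
| Sunday's | 2.00 | 4.0 |
| Sunday's | 6.00 | 24.1 |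
| Sunday's | 12.0 | 32.8 |
| Sunday's | 20.0 | 33.8 |
| Sunday's | 25.0 | 31.7 |
| Thursday's | 4.00 | 2.9 |
| Thursday's | 12.0 | 7.2 |
| Thursday's | 25.0 | 9.7 |
| Thursday's | 40.0 | 10.4 |
| Thursday's | 50.0 | 8.8 |
| Friday's | 2.00 | 2.1 |
| Friday's | 6.00 | 4.4 |
| Friday's | 12.0 | 9.0 |
| Friday's | 20.0 | 6.4 |
| Friday's | 25.0 | 8.5 |

(scatter of a reading: 1 percentage point)

- the numbers in the tables scatter with a standard deviation of 1 percentage point

* the flask with the highest amount of complex with two exchanged, in percent of the starting complex charged ("all alike" if they lie within 1.5 percentage points) (theta / eta / epsilon / alpha / all alike)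
* final complex with two exchanged, as a percentage of the starting complex charged, in theta
* final complex with two exchanged, as a percentage of the starting complex charged, in eta
* final complex with two exchanged, as a percentage of the starting complex charged, in epsilon
* final complex with two exchanged, as a percentage of the starting complex charged, in alpha

- As a fraction of the starting complex the plateaus differ widely: 18.8% on Monday, 9.63% on Thursday with twice the complex.
- Reckoned on the ligand charge, they close up. The plateau share of ligand, meaning plateau product per incoming ligand charged, is 18.8% on Monday and 19.3% on Thursday. Sunday's plateau of 32.8% gives 16.4%, and Friday's 7.97% gives 15.9%. The mean is 17.6%.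
- Doesn't the ligand simply run out? Work with what is left. On Sunday, count two ligands for each complex read as product and one for each remaining complex: that reckoning leaves a fraction 33.6% of the ligand charge over, so on this count uptake of the ligand as limiting reagent doesn't explain that stop.
- Something then holds the exchange back, perhaps reversal, perhaps loss of ligand. You have not parted the two, and alpha is where you may be wrong.
- Temperature is a real doubt: the flasks end at 40 °C, where the mean share is 16.2%, against 19.1% in the colder runs. Yet Sunday and Friday have unequal charges, so keep 17.6% with those two means as your range. With equal charges it reads directly as percent of complex.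
- Is the plateau reached in time? In each recipe the last 10.0 min run at 40 °C with the whole charge in. Sunday has the same ligand charge, and its fraction still missing falls from 87.8% to 26.4% between 2.00 min and 6.00 min, a rate of 0.300 /min.
- Run on to 10.0 min, that rate gives an estimate of 7.97% missing, or 1.4 points, less than the margin. You commit to 17.6% in each flask, hence a tie.
- The forecast, which puts alpha lower than you do, names theta, gives 19.5% for theta, 19.5% for eta, 19% for epsilon and 14% for alpha, and says “Theta is only a nominal pick among three tied flasks.”
- Theta gives 17.9%, eta 17.9%, epsilon 17.7% and alpha 17.1%, so the outcome is: all alike.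

    complex with three exchanged + incoming ligand ⇌ leaving ligand + complex with four exchanged (K = 2.50, k = 0.0650 /M/s, Ea = 57.0 kJ/mol, ΔH = −7.00 kJ/mol)
    starting complex + incoming ligand ⇌ leaving ligand + complex with one exchanged (K = 1.70, k = 0.0240 /M/s, Ea = 71.0 kJ/mol, ΔH = 1.00 kJ/mol)
    complex with two exchanged + incoming ligand ⇌ leaving ligand + complex with three exchanged (K = 0.490, k = 0.00320 /M/s, Ea = 67.0 kJ/mol, ΔH = −77.0 kJ/mol)
    complex with one exchanged + incoming ligand ⇌ leaving ligand + complex with two exchanged (K = 1.40, k = 0.0550 /M/s, Ea = 43.0 kJ/mol, ΔH = −16.0 kJ/mol)
    (constants at 40 °C)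

Your 17.6% stands against 17.9% in theta, and on theta's recipe with 0.25 M of incoming ligand it gives 44.0% where that flask holds 36.9%. In theta the half-life of complex with two exchanged by its forward step alone, into complex with three exchanged, is 110 min at 25.0 min, longer than the run's 25 min. Left until 250 min, theta holds 14.4%.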